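**Retrosynthetic overview**
1. The target is two trans-fused 2,2,5a-trimethylperhydro-1-benzoxepine units of the same absolute configuration, joined C6–CH2–CH2–C6′. The last operations are functional-group changes only: MeLi addition to the C7′ ketone, C3′ alcohol to ketone, and silyl removal.
2. Key disconnection: the bond between the bridge CH2 and C6′, made by an intermolecular lithium-enolate aldol between the α′-enolate of right-half enone 22 and left-half aldehyde 19, followed by dehydration and conjugate reduction.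
3. Both halves come from one bicyclic hydroxy ketone 9. The C8=C9 enone (Saegusa–Ito) leaves the neopentyl C6 as the only kinetic enolisation site, so the two-carbon arm (left half) and the aldol (right half) both go in at C6.
4. Ring order in 9: in a single epoxide-opening cascade of a geranylacetone-derived (S,S,S)-diepoxide enol silane, the oxepane C–O bond closes first and the cyclohexanone C–C bond second. No ring is formed after the coupling.
5. (E)-Geranylacetone comes from geranyl bromide and ethyl acetoacetate.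

Assumption: bicyclic compounds are numbered as 1-benzoxepines (O1, C2(Me)2, C3, C4, C5, C5a(Me), C6–C9, C9a; primed locants for the right half), and the ketone catalyst of step 3 (mirror image of the usual D-fructose-derived one) is bought or made from L-sorbose. Abbreviations: TBS = tert-butyldimethylsilyl, TES = triethylsilyl, TMS = trimethylsilyl.

**Route**

Step 1
Reactants: 1 geranyl bromide; 2 ethyl acetoacetate
Product: 3 ethyl (4E)-2-acetyl-5,9-dimethyldeca-4,8-dienoate (racemic at C2)
Conditions: NaH, THF, 0 °C; then 1, 0 °C to rt (2 in 1.5-fold excess)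
Reagents that add atoms: none
Why: acetoacetic ester alkylation, in which the soft sodium enolate displaces the primary allylic bromide by SN2 without touching the E-alkene.

Step 2
Reactants: 3 ethyl (4E)-2-acetyl-5,9-dimethyldeca-4,8-dienoate
Product: 5 (E)-geranylacetone (5E)-6,10-dimethylundeca-5,9-dien-2-one, via β-keto acid 4 (not isolated)
Conditions: 1 M NaOH, EtOH, 50 °C; then 1 M HCl to pH 3, 50 °C
Reagents that add atoms: none
Why: saponification followed by thermal decarboxylation of the β-keto acid gives geometrically pure E-ketone, which commercial E/Z mixtures do not guarantee.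

Step 3
Reactants: 5 (E)-geranylacetone
Product: 6 (5S,6S,9S)-5,6:9,10-diepoxy-6,10-dimethylundecan-2-one
Conditions: 1,2:4,5-di-O-isopropylidene-β-L-erythro-2,3-hexodiulo-2,6-pyranose (C12H18O6, 0.6 equiv), KHSO5 (as 2KHSO5·KHSO4·K2SO4), K2CO3, Bu4NHSO4, Na2B4O7/Na2EDTA buffer pH 10.5, MeCN/CH2(OMe)2/H2O, 0 °C
Reagents that add atoms: potassium peroxymonosulfate, [K+].OOS(=O)(=O)[O-]
Why: Shi-type asymmetric epoxidation, in which the chiral dioxirane transfers oxygen to the same enantioface of both trisubstituted alkenes through a spiro transition state and sets C5, C6 and C9 all S (the D-fructose-derived ketone would give the R series).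

Step 4
Reactants: 6 (5S,6S,9S)-diepoxy ketone
Product: 7 tert-butyl{[(5S,6S,9S)-5,6:9,10-diepoxy-6,10-dimethylundec-1-en-2-yl]oxy}dimethylsilane
Conditions: LiN(iPr)2, THF, −78 °C; TBSCl, DMPU, −78 to 0 °C
Reagents that add atoms: tert-butyldimethylsilyl chloride, CC(C)(C)[Si](C)(C)Cl
Why: kinetic deprotonation of the methyl ketone at the CH3 group and O-silylation give the terminal enol silane, and the epoxides are inert to the amide base at −78 °C.

Step 5
Reactants: 7 diepoxy TBS enol ether
Product: 9 (3S,5aS,9aS)-3-hydroxy-2,2,5a-trimethyloctahydro-1-benzoxepin-7(2H)-one (trans-fused), via TMS ether 8 (not isolated)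
Conditions: TMSOTf (1.2 equiv), 2,6-di-tert-butyl-4-methylpyridine, CH2Cl2, −78 °C; then 1 M HCl, THF, 0 °C
Reagents that add atoms: none
Why: in this Lewis acid-triggered epoxide-opening cascade the silylated terminal epoxide is opened at its tertiary carbon by the internal epoxide oxygen, and the enol silane then attacks the tertiary carbon of the resulting epoxonium ion anti to oxygen (Mukaiyama-type alkylation), so C3 and C9a keep their epoxide C–O bonds (both S), C5a forms with inversion and the ring fusion is trans.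

Step 6
Reactants: 9 bicyclic hydroxy ketone
Product: 10 (3S,5aS,9aS)-3-(TBSO)-2,2,5a-trimethyloctahydro-1-benzoxepin-7(2H)-one
Conditions: TBSOTf, 2,6-lutidine, CH2Cl2, −78 to 0 °C
Reagents that add atoms: tert-butyldimethylsilyl triflate, CC(C)(C)[Si](C)(C)OS(=O)(=O)C(F)(F)F
Why: silyl triflate silylation protects the hindered neopentyl-type secondary alcohol as a robust ether that lasts to the final step.

Step 7
Reactants: 10 TBS ether ketone
Product: 12 (3S,5aS,9aS)-3-(TBSO)-2,2,5a-trimethyl-3,4,5,5a,6,9a-hexahydro-1-benzoxepin-7(2H)-one (C8=C9 enone), via TMS enol ether 11 (not isolated)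
Conditions: LiN(iPr)2, TMSCl, THF, −78 °C; concentrate; then Pd(OAc)2 (1.1 equiv), MeCN, rt
Reagents that add atoms: none
Why: Saegusa–Ito oxidation, in which kinetic enolisation goes to the unhindered C8 and β-hydride elimination from the palladium enolate can only give the C8=C9 enone because C5a is quaternary.

Step 8
Reactants: 12 TBS enone; 13 tert-butyl bromoacetate
Product: 14 tert-butyl 2-[(3S,5aS,9aS)-3-(TBSO)-2,2,5a-trimethyl-7-oxo-2,3,4,5,5a,6,7,9a-octahydro-1-benzoxepin-6-yl]acetate (both C6 epimers)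
Conditions: LiN(iPr)2, THF, −78 °C; then 13, DMPU, −78 to −20 °C
Reagents that add atoms: none
Why: the enone can be deprotonated kinetically only at the α′ carbon C6, and SN2 alkylation of this cross-conjugated enolate with the reactive α-bromo ester places the two-carbon arm there (the C6 configuration is corrected in step 9).

Step 9
Reactants: 14 alkylated enone
Product: 16 tert-butyl 2-[(3S,5aS,6S,9aS)-3-(TBSO)-2,2,5a-trimethyl-7-oxodecahydro-1-benzoxepin-6-yl]acetate, via 6-epimer 15 (not isolated)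
Conditions: H2 (1 atm), Pd/C, EtOAc, rt; filter; then NaOMe (0.3 equiv), MeOH, rt
Reagents that add atoms: none
Why: catalytic hydrogenation saturates the enone, and base equilibration through the enolate then moves the C6 substituent into the more stable equatorial position cis to the axial angular methyl, which is the configuration of the target.

Step 10
Reactants: 16 keto ester
Product: 17 tert-butyl 2-[(3S,5aS,6R,9aS)-3-(TBSO)-2,2,5a-trimethyl-7-methylidenedecahydro-1-benzoxepin-6-yl]acetate
Conditions: Ph3PCH3Br (4 equiv), KOtBu (3.8 equiv), toluene, rt; then 16, 80 °C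
Reagents that add atoms: methyltriphenylphosphonium bromide, C[P+](c1ccccc1)(c1ccccc1)c1ccccc1.[Br-]
Why: Wittig methylenation converts the ketone into the exocyclic alkene while the tert-butyl ester is inert to the ylide, and any enolisation at C6 only returns the favoured equatorial epimer.

Step 11
Reactants: 17 methylidene ester
Product: 18 2-[(3S,5aS,6R,9aS)-3-(TBSO)-2,2,5a-trimethyl-7-methylidenedecahydro-1-benzoxepin-6-yl]ethanol
Conditions: LiAlH4, THF, 0 °C to rt
Reagents that add atoms: none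
Why: hydride reduction of the ester to the primary alcohol leaves the alkene and silyl ether untouched.

Step 12
Reactants: 18 primary alcohol
Product: 19 2-[(3S,5aS,6R,9aS)-3-(TBSO)-2,2,5a-trimethyl-7-methylidenedecahydro-1-benzoxepin-6-yl]acetaldehyde
Conditions: Dess–Martin periodinane, pyridine, CH2Cl2, 0 °C to rt
Reagents that add atoms: none
Why: Dess–Martin oxidation gives the aldehyde under buffered, non-epimerising conditions that do not isomerise the exocyclic alkene.

Step 13
Reactants: 9 bicyclic hydroxy ketone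
Product: 20 (3S,5aS,9aS)-3-(TESO)-2,2,5a-trimethyloctahydro-1-benzoxepin-7(2H)-one
Conditions: TESCl, imidazole, DMF, rt
Reagents that add atoms: chlorotriethylsilane, CC[Si](CC)(CC)Cl
Why: silylation with the more labile triethylsilyl group marks the right-half C3′ oxygen for later selective release next to the left-half TBS ether.

Step 14
Reactants: 20 TES ether ketone
Product: 22 (3S,5aS,9aS)-3-(TESO)-2,2,5a-trimethyl-3,4,5,5a,6,9a-hexahydro-1-benzoxepin-7(2H)-one (C8=C9 enone), via TMS enol ether 21 (not isolated)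
Conditions: LiN(iPr)2, TMSCl, THF, −78 °C; concentrate; then Pd(OAc)2 (1.1 equiv), MeCN, rt
Reagents that add atoms: none
Why: Saegusa–Ito oxidation as in step 7, with the same regiochemical guarantee from the quaternary C5a.

Step 15
Reactants: 22 TES enone (1.2 equiv); 19 aldehyde
Product: 23 β-hydroxy ketone (aldol adduct; left 7-methylidene unit–CH2–CH(OH)–C6′ of the right 7′-oxo-8′-ene unit; mixture at the carbinol carbon and C6′)
Conditions: LiN(iPr)2, THF, −78 °C, 45 min; then 19, −78 °C, 30 min; AcOH quench at −78 °C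
Reagents that add atoms: none
Why: intermolecular lithium-enolate aldol addition, in which the only kinetic enolate of 22 (α′, C6′) adds to the unhindered aldehyde faster than proton transfer, and the two new stereocentres are erased or reset in steps 16 and 17.

Step 16
Reactants: 23 aldol adduct
Product: 25 cross-conjugated dienone (C6′ exocyclic alkylidene and C8′=C9′; E/Z mixture), via mesylate 24 (not isolated)
Conditions: MsCl, Et3N, CH2Cl2, 0 °C; then DBU, rt
Reagents that add atoms: none
Why: mesylation and E1cB elimination of the β-mesyloxy ketone remove the aldol hydroxyl as the conjugated alkene, whose geometry is irrelevant.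

Step 17
Reactants: 25 dienone
Product: 26 saturated ketone (left (3S,5aS,6R,9aS)-3-OTBS-7-methylidene unit; right (3S,5aS,6S,9aS)-3-OTES-7-oxo unit; C6–CH2CH2–C6′)
Conditions: [(Ph3P)CuH]6 (0.8 equiv), H2O, benzene/THF, rt; then NaOMe (0.2 equiv), MeOH, rt
Reagents that add atoms: none
Why: copper hydride conjugate reduction saturates both enone alkenes without touching the isolated 1,1-disubstituted alkene, and enolate protonation anti to the angular methyl plus base equilibration leave the C6′ side chain equatorial (6′S).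

Step 18
Reactants: 26 ketone
Product: 27 tertiary alcohol (7′R; axial OH and equatorial CH3 at C7′)
Conditions: CeCl3 (anhydrous), MeLi, THF, −78 to −40 °C; H2O quench
Reagents that add atoms: methyllithium, [Li]C
Why: organocerium 1,2-addition suppresses enolisation of the hindered ketone, and the methyl group enters equatorially because the axial trajectory is blocked by the syn-axial C5a′ methyl, giving the axial hydroxyl cis to that methyl as in the target.

Step 19
Reactants: 27 bis-silyl tertiary alcohol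
Product: 28 C3′ secondary alcohol (TES removed; TBS retained)
Conditions: HF·pyridine, pyridine, THF, 0 °C to rt
Reagents that add atoms: none
Why: buffered fluoride desilylation cleaves the triethylsilyl ether far faster than the hindered TBS ether and leaves the tertiary alcohol and alkene alone.

Step 20
Reactants: 28 diol mono-TBS ether
Product: 29 C3′ ketone (3-O-TBS ether of the target)
Conditions: Dess–Martin periodinane, pyridine, CH2Cl2, rt
Reagents that add atoms: none
Why: Dess–Martin oxidation converts the only secondary alcohol into the oxepanone and cannot oxidise the tertiary alcohol.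

Step 21
Reactants: 29 TBS-protected target
Product: 30 CNP0160418.1
Conditions: Bu4NF, THF, rt to 45 °C
Reagents that add atoms: none
Why: fluoride desilylation frees the left-half C3 alcohol under non-acidic conditions, and the ketone has no epimerisable α-stereocentre.

**Compound list**
1 | geranyl bromide, (2E)-1-bromo-3,7-dimethylocta-2,6-diene | CC(C)=CCC/C(C)=C/CBr | starting material
2 | ethyl acetoacetate | CCOC(=O)CC(C)=O | starting material
3 | ethyl (4E)-2-acetyl-5,9-dimethyldeca-4,8-dienoate (racemic at C2) | CC(C)=CCC/C(C)=C/CC(C(C)=O)C(=O)OCC | intermediate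
4 | (4E)-2-acetyl-5,9-dimethyldeca-4,8-dienoic acid (not isolated) | CC(C)=CCC/C(C)=C/CC(C(C)=O)C(=O)O | intermediate
5 | (E)-geranylacetone, (5E)-6,10-dimethylundeca-5,9-dien-2-one | CC(C)=CCC/C(C)=C/CCC(C)=O | intermediate
6 | (5S,6S,9S)-5,6:9,10-diepoxy-6,10-dimethylundecan-2-one | CC(=O)CC[C@@H]1O[C@@]1(C)CC[C@@H]1OC1(C)C | intermediate
7 | TBS enol ether of 6 (terminal, C1=C2) | C=C(O[Si](C)(C)C(C)(C)C)CC[C@@H]1O[C@@]1(C)CC[C@@H]1OC1(C)C | intermediate
8 | (3S,5aS,9aS)-2,2,5a-trimethyl-3-(trimethylsilyloxy)octahydro-1-benzoxepin-7(2H)-one (not isolated) | O=C1CC[C@@H]2OC(C)(C)[C@@H](O[Si](C)(C)C)CC[C@@]2(C)C1 | intermediate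
9 | (3S,5aS,9aS)-3-hydroxy-2,2,5a-trimethyloctahydro-1-benzoxepin-7(2H)-one, trans-fused | O=C1CC[C@@H]2OC(C)(C)[C@@H](O)CC[C@@]2(C)C1 | intermediate
10 | 3-O-TBS ether of 9 | O=C1CC[C@@H]2OC(C)(C)[C@@H](O[Si](C)(C)C(C)(C)C)CC[C@@]2(C)C1 | intermediate
11 | C7=C8 TMS enol ether of 10 (not isolated) | C[Si](C)(C)OC1=CC[C@@H]2OC(C)(C)[C@@H](O[Si](C)(C)C(C)(C)C)CC[C@@]2(C)C1 | intermediate
12 | (3S,5aS,9aS)-3-(TBSO)-2,2,5a-trimethyl-3,4,5,5a,6,9a-hexahydro-1-benzoxepin-7(2H)-one | O=C1C=C[C@@H]2OC(C)(C)[C@@H](O[Si](C)(C)C(C)(C)C)CC[C@@]2(C)C1 | intermediate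
13 | tert-butyl bromoacetate | BrCC(=O)OC(C)(C)C | starting material
14 | tert-butyl 2-[(3S,5aS,9aS)-3-(TBSO)-2,2,5a-trimethyl-7-oxo-2,3,4,5,5a,6,7,9a-octahydro-1-benzoxepin-6-yl]acetate, C6 epimer mixture | O=C1C=C[C@@H]2OC(C)(C)[C@@H](O[Si](C)(C)C(C)(C)C)CC[C@@]2(C)C1CC(=O)OC(C)(C)C | intermediate
15 | tert-butyl 2-[(3S,5aS,6R,9aS)-3-(TBSO)-2,2,5a-trimethyl-7-oxodecahydro-1-benzoxepin-6-yl]acetate (6-epimer, axial arm; not isolated) | O=C1CC[C@@H]2OC(C)(C)[C@@H](O[Si](C)(C)C(C)(C)C)CC[C@@]2(C)[C@H]1CC(=O)OC(C)(C)C | intermediate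
16 | tert-butyl 2-[(3S,5aS,6S,9aS)-3-(TBSO)-2,2,5a-trimethyl-7-oxodecahydro-1-benzoxepin-6-yl]acetate (equatorial arm) | O=C1CC[C@@H]2OC(C)(C)[C@@H](O[Si](C)(C)C(C)(C)C)CC[C@@]2(C)[C@@H]1CC(=O)OC(C)(C)C | intermediate
17 | tert-butyl 2-[(3S,5aS,6R,9aS)-3-(TBSO)-2,2,5a-trimethyl-7-methylidenedecahydro-1-benzoxepin-6-yl]acetate | C=C1CC[C@@H]2OC(C)(C)[C@@H](O[Si](C)(C)C(C)(C)C)CC[C@@]2(C)[C@@H]1CC(=O)OC(C)(C)C | intermediate
18 | 2-[(3S,5aS,6R,9aS)-3-(TBSO)-2,2,5a-trimethyl-7-methylidenedecahydro-1-benzoxepin-6-yl]ethanol | C=C1CC[C@@H]2OC(C)(C)[C@@H](O[Si](C)(C)C(C)(C)C)CC[C@@]2(C)[C@@H]1CCO | intermediate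
19 | 2-[(3S,5aS,6R,9aS)-3-(TBSO)-2,2,5a-trimethyl-7-methylidenedecahydro-1-benzoxepin-6-yl]acetaldehyde | C=C1CC[C@@H]2OC(C)(C)[C@@H](O[Si](C)(C)C(C)(C)C)CC[C@@]2(C)[C@@H]1CC=O | intermediate
20 | 3-O-TES ether of 9 | O=C1CC[C@@H]2OC(C)(C)[C@@H](O[Si](CC)(CC)CC)CC[C@@]2(C)C1 | intermediate
21 | C7=C8 TMS enol ether of 20 (not isolated) | C[Si](C)(C)OC1=CC[C@@H]2OC(C)(C)[C@@H](O[Si](CC)(CC)CC)CC[C@@]2(C)C1 | intermediate
22 | (3S,5aS,9aS)-3-(TESO)-2,2,5a-trimethyl-3,4,5,5a,6,9a-hexahydro-1-benzoxepin-7(2H)-one | O=C1C=C[C@@H]2OC(C)(C)[C@@H](O[Si](CC)(CC)CC)CC[C@@]2(C)C1 | intermediate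
23 | aldol adduct: 6′-{1-hydroxy-2-[left 3-OTBS-7-methylidene unit-6-yl]ethyl} derivative of 22, mixture at CH(OH) and C6′ | C=C1CC[C@@H]2OC(C)(C)[C@@H](O[Si](C)(C)C(C)(C)C)CC[C@@]2(C)[C@@H]1CC(O)C1[C@]2(C)CC[C@H](O[Si](CC)(CC)CC)C(C)(C)O[C@H]2C=CC1=O | intermediate
24 | methanesulfonate of 23 (not isolated) | C=C1CC[C@@H]2OC(C)(C)[C@@H](O[Si](C)(C)C(C)(C)C)CC[C@@]2(C)[C@@H]1CC(OS(C)(=O)=O)C1[C@]2(C)CC[C@H](O[Si](CC)(CC)CC)C(C)(C)O[C@H]2C=CC1=O | intermediate
25 | cross-conjugated dienone (6′-alkylidene, C8′=C9′), E/Z mixture | C=C1CC[C@@H]2OC(C)(C)[C@@H](O[Si](C)(C)C(C)(C)C)CC[C@@]2(C)[C@@H]1CC=C1[C@]2(C)CC[C@H](O[Si](CC)(CC)CC)C(C)(C)O[C@H]2C=CC1=O | intermediate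
26 | (3S,5aS,6S,9aS)-6-{2-[(3S,5aS,6R,9aS)-3-(TBSO)-2,2,5a-trimethyl-7-methylidenedecahydro-1-benzoxepin-6-yl]ethyl}-3-(TESO)-2,2,5a-trimethyloctahydro-1-benzoxepin-7(2H)-one | C=C1CC[C@@H]2OC(C)(C)[C@@H](O[Si](C)(C)C(C)(C)C)CC[C@@]2(C)[C@@H]1CC[C@H]1[C@]2(C)CC[C@H](O[Si](CC)(CC)CC)C(C)(C)O[C@H]2CCC1=O | intermediate
27 | 7′R tertiary alcohol from 26 (7′-methyl, 7′-OH axial; 3-OTBS, 3′-OTES) | C=C1CC[C@@H]2OC(C)(C)[C@@H](O[Si](C)(C)C(C)(C)C)CC[C@@]2(C)[C@@H]1CC[C@H]1[C@]2(C)CC[C@H](O[Si](CC)(CC)CC)C(C)(C)O[C@H]2CC[C@@]1(C)O | intermediate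
28 | 3′,7′-diol with 3-OTBS (3′S secondary alcohol free) | C=C1CC[C@@H]2OC(C)(C)[C@@H](O[Si](C)(C)C(C)(C)C)CC[C@@]2(C)[C@@H]1CC[C@H]1[C@]2(C)CC[C@H](O)C(C)(C)O[C@H]2CC[C@@]1(C)O | intermediate
29 | 3-O-TBS ether of the target (3′-ketone) | C=C1CC[C@@H]2OC(C)(C)[C@@H](O[Si](C)(C)C(C)(C)C)CC[C@@]2(C)[C@@H]1CC[C@H]1[C@]2(C)CCC(=O)C(C)(C)O[C@H]2CC[C@@]1(C)O | intermediate
30 | CNP0160418.1, (5aS,6S,7R,9aS)-7-hydroxy-6-{2-[(3S,5aS,6R,9aS)-3-hydroxy-2,2,5a-trimethyl-7-methylidenedecahydro-1-benzoxepin-6-yl]ethyl}-2,2,5a,7-tetramethyloctahydro-1-benzoxepin-3(2H)-one | C=C1CC[C@@H]2OC(C)(C)[C@@H](O)CC[C@@]2(C)[C@@H]1CC[C@H]1[C@]2(C)CCC(=O)C(C)(C)O[C@H]2CC[C@@]1(C)O | target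

**Totals**
Total step count: 21. Longest linear sequence: 19 steps (steps 1–12, then 15–21). The right half needs steps 1–5, 13 and 14 before the union.

**Three steps most likely to fail, with fallbacks**

Step 5 (cascade): the enol silane may be O-alkylated, or the epoxonium ion may be intercepted before the C–C bond forms. Fallback, setting out from 5 and returning at 8: switch the terminating nucleophile to a carbon-only allylsilane. Ketone 5 is converted with LiN(iPr)2 and PhNTf2 into the kinetic enol triflate F1. Kumada coupling with Me3SiCH2MgCl and Pd(PPh3)4 gives the 2-substituted allylsilane F2. The epoxidation of step 3 (only the two trisubstituted alkenes are good substrates) gives the (S,S,S)-diepoxide F3. TMSOTf with 2,6-di-tert-butyl-4-methylpyridine at −78 °C closes both rings to the 7-methylidene TMS ether F4. Ozonolysis (O3, CH2Cl2, −78 °C; Me2S) then gives ketone 8, which is desilylated as in step 5.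

Step 15 (aldol union): the neopentyl α′-enolate may add slowly, the aldehyde may be enolised, or the adduct may revert. Fallback, setting out from 18 (with 22) and returning at 26: join the halves by enolate alkylation instead. Alcohol 18 is converted with I2, PPh3 and imidazole into the primary iodide F5. This alkylates the same lithium α′-enolate of 22 (LiN(iPr)2, THF/DMPU, −78 to 0 °C) to give the mono-enone F6. The conditions of step 17 then reduce the one remaining ring enone and equilibrate C6′ to give 26.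

Step 18 (methyl addition): the hindered, α-branched ketone may enolise or give a poor diastereomer ratio. Fallback, setting out from 26 and returning at 27: build the carbinol through an epoxide. Corey–Chaykovsky reaction with dimethylsulfoxonium methylide (Me3S(O)I, NaH, DMSO) gives, under thermodynamic control, the spiro-epoxide F7 with equatorial CH2 and axial oxygen. LiEt3BH in THF opens it at the CH2 carbon to give 27 with the same axial hydroxyl.

**Further compounds**
F1 | step 5 | (5E)-6,10-dimethylundeca-1,5,9-trien-2-yl trifluoromethanesulfonate | CC(C)=CCC/C(C)=C/CCC(=C)OS(=O)(=O)C(F)(F)F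
F2 | step 5 | [(5E)-6,10-dimethyl-2-methylideneundeca-5,9-dien-1-yl]trimethylsilane | CC(C)=CCC/C(C)=C/CCC(=C)C[Si](C)(C)C
F3 | step 5 | trimethyl{2-methylidene-4-[(2S,3S)-3-methyl-3-{2-[(2S)-3,3-dimethyloxiran-2-yl]ethyl}oxiran-2-yl]butyl}silane | C=C(C[Si](C)(C)C)CC[C@@H]1O[C@@]1(C)CC[C@@H]1OC1(C)C
F4 | step 5 | trimethyl{[(3S,5aS,9aS)-2,2,5a-trimethyl-7-methylidenedecahydro-1-benzoxepin-3-yl]oxy}silane | C=C1CC[C@@H]2OC(C)(C)[C@@H](O[Si](C)(C)C)CC[C@@]2(C)C1
F5 | step 15 | tert-butyl{[(3S,5aS,6R,9aS)-6-(2-iodoethyl)-2,2,5a-trimethyl-7-methylidenedecahydro-1-benzoxepin-3-yl]oxy}dimethylsilane | C=C1CC[C@@H]2OC(C)(C)[C@@H](O[Si](C)(C)C(C)(C)C)CC[C@@]2(C)[C@@H]1CCI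
F6 | step 15 | 8′,9′-didehydro derivative of 26 (mono-enone, C6′ epimer mixture) | C=C1CC[C@@H]2OC(C)(C)[C@@H](O[Si](C)(C)C(C)(C)C)CC[C@@]2(C)[C@@H]1CCC1[C@]2(C)CC[C@H](O[Si](CC)(CC)CC)C(C)(C)O[C@H]2C=CC1=O
F7 | step 18 | spiro-epoxide of 26 at C7′ (oxygen axial and cis to the C5a′ methyl, CH2 equatorial) | C=C1CC[C@@H]2OC(C)(C)[C@@H](O[Si](C)(C)C(C)(C)C)CC[C@@]2(C)[C@@H]1CC[C@H]1[C@]2(C)CC[C@H](O[Si](CC)(CC)CC)C(C)(C)O[C@H]2CC[C@]13CO3
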